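(The data are simulated with made-up constants; scatter was added.)

A count of 0.136 is what the south-west run had spent by its last reading. The turnover count n is minus the natural logarithm of the fraction of substrate left. The coupling partner is charged above the substrate, so the loss is treated as pseudo-first-order, and n scales with partner charge times time.

the same everywhere: substrate 27 mM

| charge | coupling partner | temperature | remark | time |
|---|---|---|---|---|
| north-east | 68 mM | 75 °C | run made earlier |  |
| south-west | 100 mM | 86 °C | run made earlier |  |
| Wednesday's | 135 mM | 70 °C |  | 20 min |
| Monday's | 135 mM | 90 °C |  | 20 min |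

| run | time / min | side product / % | target / % | substrate / % | intermediate / % |
|---|---|---|---|---|---|
| north-east | 1.00 | 0 | 0 | 99.2 | 0.2 |
| north-east | 1.33 | 0.2 | 0.5 | 99.4 | 1.9 |
| north-east | 2.00 | 0 | 0 | 97.7 | 1.4 |
| north-east | 3.00 | 0 | 1.0 | 96.9 | 2.2 |
| north-east | 5.00 | 0.3 | 0 | 95.7 | 4.5 |
| north-east | 8.00 | 0 | 0.6 | 92.6 | 5.3 |
| north-east | 12.0 | 0.1 | 3.4 | 89.5 | 6.5 |
| south-west | 0.333 | 0.2 | 0.3 | 98.2 | 1.1 |
| south-west | 0.833 | 0 | 0 | 98.3 | 3.0 |
| south-west | 1.33 | 0 | 0.8 | 95.8 | 3.9 |
| south-west | 2.50 | 0 | 1.4 | 92.2 | 6.0 |
| south-west | 4.00 | 0.3 | 3.5 | 88.5 | 8.4 |
| south-west | 5.00 | 0 | 4.2 | 87.3 | 8.7 |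

(each reading ± 0.5 percentage points)

- which of these there is most of at the end, counted by the substrate in it, Wednesday's (side product / target / substrate / intermediate)
- which of these there is most of at the end, counted by the substrate in it, Monday's (side product / target / substrate / intermediate)
- amount of the one of these that there is most of at the end, in percent of the substrate charged, Wednesday's
- amount of the one of these that there is most of at the end, in percent of the substrate charged, Monday's

- reactions considered so far: substrate + coupling partner <-> intermediate; intermediate -> target; intermediate -> side product; target <-> isomer of the product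
- a reading of target is of its free form alone

The north-east run reads n = 0.111 at its last point. Per unit of partner and time, the south-west count is 2.00 times the north-east one. That ratio belongs to the step from 75 °C to 86 °C, and it carries the scatter of the readings.

Two chemists scale this up. The first takes the count at face value. Wednesday's flask gets 0.268, which leaves 76.5% of substrate, so substrate leads there. Monday's flask gets 0.943, which leaves 38.9%. Target then leads if it holds 63.8% of what has left the substrate, and she expects that.

The second objects that a forward pass is no loss for good, since the first step is reversible. In the south-west run, n per minute at the last reading is 0.836 of its value at 2.50 min. This is a rough reading. Multiplying gives 0.789 for Monday's flask, the net turnover count. Substrate then stands at 45.4%, and target must hold 83.3% of the rest. At the south-west run's last reading it held 32.6%. She doubts it climbs so far, and says substrate leads.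

The forecast took the first side: substrate at 80% on Wednesday's, target at 43% on Monday's, “a close call against substrate”.

Wednesday's flask ends with substrate at 78.1%. Monday's flask ends with substrate at 47.2%, and target stands at 35.6%.

    substrate + coupling partner ⇌ intermediate (K = 3.90 M⁻¹, k = 0.120 M⁻¹ min⁻¹, Ea = 70.0 kJ mol⁻¹, ΔH = −12.0 kJ mol⁻¹)
    intermediate → target (k = 0.0370 min⁻¹, Ea = 91.0 kJ mol⁻¹)
    intermediate → side product (k = 0.00340 min⁻¹, Ea = 118 kJ mol⁻¹)
    target ⇌ isomer of the product (K = 0.170, k = 0.00900 min⁻¹, Ea = 99.0 kJ mol⁻¹, ΔH = −21.0 kJ mol⁻¹)
    (constants at 70 °C)

Monday's flask ends with less substrate than Wednesday's, mainly because of the difference in temperature. Part of why substrate still leads on Monday's is the way back from intermediate, together with the time of the reading. Without that way back, Monday's substrate ends at 31.7%, and left until 200 min it stands at 0.206%. The first view's region is a hotter flask. With the same charge and time at 95 °C, the net count scales to 1.08, so substrate is reckoned at 34.0% and target needs 51.4% of the rest. That flask gives 36.5% of substrate and 45.3% of target, so target leads.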